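**Retrosynthetic overview**

1. The 8-propionate and 11-acetate are disconnected to (1R,7S,8R,10S)-8,11-dihydroxyguai-4-en-3-one. Its C4=C5 enone and C1–H come from a C3 dioxolane with a C1=C5 alkene by hydrolysis, conjugation and equilibration.
2. C11 with its two methyls comes from a C7 methyl ester (MeMgBr). The cis C7/C8 pair comes from reduction of a C8 keto ester with dynamic kinetic resolution.
3. Key disconnection, C6–C7 and C9–C10: formal (4+3) cycloaddition of an exocyclic diene C6=C5–C1=C10 on the five-membered ring with a siloxyvinyl diazoacetate (C7, C8, C9 and ester carbon C11) under a chiral dirhodium catalyst, which sets C10.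
4. Feature used: in the seven-membered ring C7 carries an ester-level carbon (C11) beside oxygenated C8, and C10 is a methyl stereocentre with no neighbouring handle. C7(C11)–C8(O)–C9 is the imprint of the diazoacetate and C10 the terminus of the diene.
5. Ring order: the five-membered ring is bought as 1,4-dioxaspiro[4.4]nonan-7-one and the seven-membered ring is closed in the key step. The C4 methyl is placed before the cycloaddition, because without it the later enone has no preference between C4=C5 and C1=C2.

Key step: step 7

Numbering: guaiane numbering throughout (C1 and C5 are the ring-fusion carbons, C1 bonded to C2 and C10, C5 to C4 and C6; C3 is the carbonyl or ketal carbon; C4 and C10 bear methyls; C11 sits on C7).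

Assumption: Rh2(R-PTAD)4 is taken to deliver the carbenoid to the diene face that leads to 10S (end-on approach model for donor/acceptor carbenoids); if a first run shows the opposite sense, Rh2(S-PTAD)4 is used in the same way.

Remark: the C4 methyl centre is racemic in the diene and is carried as a mixture of epimers until step 11, where C4 becomes sp2.

**Route**

Step 1
Reactants: 1 1,4-dioxaspiro[4.4]nonan-7-one; 2 acetaldehyde
Product: 4 aldol 8-(1-hydroxyethyl)-1,4-dioxaspiro[4.4]nonan-7-one (diastereomer mixture), via lithium enolate 3 (not isolated)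
Conditions: LiN(iPr)2, THF, −78 °C; then CH3CHO, −78 °C; then AcOH
Reagents that add atoms: none
Why: Directed aldol addition: the amide base removes the less hindered C8 proton remote from the ketal (kinetic enolate) and the enolate adds to acetaldehyde; the two new stereocentres are lost in step 2.

Step 2
Reactants: 4 aldol 8-(1-hydroxyethyl)-1,4-dioxaspiro[4.4]nonan-7-one
Product: 6 (E)-8-ethylidene-1,4-dioxaspiro[4.4]nonan-7-one, via mesylate 5 (not isolated)
Conditions: MsCl, Et3N, CH2Cl2, 0 °C; then DBU, 0 °C to rt
Reagents that add atoms: none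
Why: Mesylation and E1cB elimination complete the aldol condensation and should give the conjugated exocyclic enone as the E isomer, in which the methyl group avoids the carbonyl oxygen.

Step 3
Reactants: 6 (E)-8-ethylidene-1,4-dioxaspiro[4.4]nonan-7-one
Product: 8 (E)-8-ethylidene-6-methyl-1,4-dioxaspiro[4.4]nonan-7-one (racemic), via lithium enolate 7 (not isolated)
Conditions: LiN(iPr)2, THF, −78 °C; then MeI, DMPU, −78 to −40 °C
Reagents that add atoms: iodomethane, CI
Why: Enolate alkylation: kinetic deprotonation at C6, the only α-CH2 of the enone, and SN2 methylation place the future C4 methyl; the new centre is racemic and is erased in step 11, and the enolate is kept cold so that the β-ketal oxygen is not expelled.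

Step 4
Reactants: 8 (E)-8-ethylidene-6-methyl-1,4-dioxaspiro[4.4]nonan-7-one
Product: 9 (E)-8-ethylidene-6-methyl-7-methylene-1,4-dioxaspiro[4.4]nonane (racemic)
Conditions: Ph3PCH3Br, KOtBu, THF, 0 °C; then 8, 0 °C to rt
Reagents that add atoms: methyltriphenylphosphonium bromide, C[P+](c1ccccc1)(c1ccccc1)c1ccccc1.[Br-]
Why: Wittig methylenation of the ketone gives the 1,3-diene, held s-cis by the five-membered ring, and leaves the (E)-ethylidene geometry untouched.

Step 5
Reactants: 10 methyl acetoacetate
Product: 11 methyl 2-diazo-3-oxobutanoate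
Conditions: 4-acetamidobenzenesulfonyl azide, Et3N, MeCN, 0 °C to rt
Reagents that add atoms: 4-acetamidobenzenesulfonyl azide, CC(=O)Nc1ccc(cc1)S(=O)(=O)N=[N+]=[N-]
Why: Regitz diazo transfer to the active methylene of the β-keto ester.

Step 6
Reactants: 11 methyl 2-diazo-3-oxobutanoate
Product: 12 methyl 3-(tert-butyldimethylsilyloxy)-2-diazobut-3-enoate
Conditions: TBSOTf, Et3N, CH2Cl2, 0 °C
Reagents that add atoms: tert-butyldimethylsilyl trifluoromethanesulfonate, CC(C)(C)[Si](C)(C)OS(=O)(=O)C(F)(F)F
Why: Soft enolisation of the methyl ketone and O-silylation (silyl enol ether formation) give the siloxyvinyl diazoacetate; the diazo group is stable to the amine base.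

Step 7
Reactants: 9 (E)-8-ethylidene-6-methyl-7-methylene-1,4-dioxaspiro[4.4]nonane (2.5 equiv); 12 methyl 3-(tert-butyldimethylsilyloxy)-2-diazobut-3-enoate
Product: 14 (10S)-cycloadduct: C7 methyl ester and C8 TBS enol ether (C7=C8) with C1=C5 alkene and C3 dioxolane and C4 methyl (C4 epimers), via divinylcyclopropane 13 (not isolated)
Conditions: Rh2(R-PTAD)4 (1 mol %), hexanes, −26 °C, slow addition of 12; then rt
Reagents that add atoms: none
Why: Rh2(R-PTAD)4, a divalent rhodium carboxylate, releases N2 from 12, and the donor/acceptor vinylcarbenoid cyclopropanates the 1,1-disubstituted C5=C6 methylene of 9 (C6–C7, then C5–C7) to give the cis-divinylcyclopropane 13, which undergoes a Cope rearrangement through a boat transition state that breaks C5–C7 and forms C9–C10. The closest known reaction type is the enantioselective formal (4+3) cycloaddition (tandem cyclopropanation and Cope rearrangement) of siloxyvinyl diazoacetates with dienes under chiral dirhodium tetracarboxylates. The seven-membered ring closes in the sigmatropic (3,3) step by expansion of the three-membered ring, with both new bonds on the same face of the diene. C10 is the only new stereocentre that survives; the catalyst selects the diene face, and because the (E)-ethylidene methyl points away from the cyclopropane in the boat, that choice is relayed to 10S. The step needs site selectivity (the unhindered methylene against the trisubstituted ethylidene), the siloxyvinyl group cis to the C1 vinyl arm (the donor group prefers the π-substituent of the alkene, and the ring locks the diene s-cis), and catalyst control over the racemic C4 methyl, for which 9 is used in excess so that its better-matched enantiomer reacts first.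

Step 8
Reactants: 14 (10S)-cycloadduct
Product: 15 (10S)-β-keto ester: C8 ketone and C7 methyl ester with C1=C5 alkene and C3 dioxolane (C4 and C7 epimers)
Conditions: Bu4NF, AcOH, THF, 0 °C
Reagents that add atoms: none
Why: Desilylation: fluoride cleaves the Si–O bond of the silyl enol ether and the buffered enolate is protonated to the β-keto ester; C7 stays epimerisable and is fixed in step 9.

Step 9
Reactants: 15 (10S)-β-keto ester
Product: 16 (7S,8R,10S)-cis-hydroxy ester: C8 hydroxyl and C7 methyl ester with C1=C5 alkene and C3 dioxolane (C4 epimers)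
Conditions: (R)-selective ketoreductase (chosen from a commercial panel), NADP+ (cat.), iPrOH, phosphate buffer pH 7, DMSO, 30 °C
Reagents that add atoms: none
Why: Enzymatic ketone reduction with dynamic kinetic resolution: C7 epimerises through the enol faster than reduction, and the enzyme should reduce only the 7S epimer from one face of C8 to give the cis (7S,8R) hydroxy ester, as known for 2-oxocycloalkanecarboxylates; C10 is not touched.

Step 10
Reactants: 16 (7S,8R,10S)-cis-hydroxy ester
Product: 18 (7S,8R,10S)-diol: C8 hydroxyl and C7 2-hydroxypropan-2-yl with C1=C5 alkene and C3 dioxolane (C4 epimers), via methyl ketone 17 (not isolated)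
Conditions: MeMgBr (6 equiv), THF, −20 °C to rt
Reagents that add atoms: methylmagnesium bromide, C[Mg]Br
Why: Double Grignard addition to the ester through the methyl ketone builds C11 with its two methyls; the C8 alkoxide formed first prevents β-elimination, and addition to the ketone should outrun enolisation, so C7 is kept.

Step 11
Reactants: 18 (7S,8R,10S)-diol
Product: 21 (1R,7S,8R,10S)-8,11-dihydroxyguai-4-en-3-one, via β,γ-unsaturated ketone 19 (not isolated), via 1-epimer 20 (not isolated)
Conditions: TsOH·H2O (cat.), THF/H2O, 40 °C; then K2CO3, MeOH, rt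
Reagents that add atoms: water, O
Why: Acetal hydrolysis frees the C3 ketone, acid-catalysed enolisation towards the more substituted C4 moves the alkene into the tetrasubstituted C4=C5 position (C4 centre erased), and carbonate-mediated equilibration through the extended enolate should set C1 thermodynamically with H1 syn to the C10 methyl, the arrangement in which the C1–C2 bond and the C10 methyl are trans.

Step 12
Reactants: 21 (1R,7S,8R,10S)-8,11-dihydroxyguai-4-en-3-one
Product: 22 (1R,7S,8R,10S)-11-hydroxy-8-propanoyloxyguai-4-en-3-one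
Conditions: (EtCO)2O, DMAP (cat.), pyridine, CH2Cl2, 0 °C to rt
Reagents that add atoms: propanoic anhydride, CCC(=O)OC(=O)CC
Why: DMAP-catalysed acylation of the secondary C8 hydroxyl; the tertiary C11 hydroxyl is too hindered to react at this temperature.

Step 13
Reactants: 22 (1R,7S,8R,10S)-11-hydroxy-8-propanoyloxyguai-4-en-3-one
Product: 23 target (1R,7S,8R,10S)-11-acetoxy-8-propanoyloxyguai-4-en-3-one
Conditions: Ac2O, DMAP, Et3N, CH2Cl2, 40 °C
Reagents that add atoms: acetic anhydride, CC(=O)OC(C)=O
Why: DMAP-catalysed acetylation of the tertiary alcohol under basic, non-ionising conditions, which avoid a C11 cation and should leave the enone and C1 alone.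

**Compound list**

1 | 1,4-dioxaspiro[4.4]nonan-7-one | O=C1CCC2(C1)OCCO2 | starting material
2 | acetaldehyde | CC=O | starting material
3 | lithium enolate of 1 (C7–C8 enolate) | [Li]OC1=CCC2(C1)OCCO2 | intermediate
4 | 8-(1-hydroxyethyl)-1,4-dioxaspiro[4.4]nonan-7-one (diastereomer mixture) | CC(O)C1CC2(CC1=O)OCCO2 | intermediate
5 | mesylate of 4 | CC(OS(C)(=O)=O)C1CC2(CC1=O)OCCO2 | intermediate
6 | (E)-8-ethylidene-1,4-dioxaspiro[4.4]nonan-7-one | C/C=C1\CC2(OCCO2)CC1=O | intermediate
7 | lithium enolate of 6 (C6–C7 enolate) | C/C=C1\CC2(OCCO2)C=C1O[Li] | intermediate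
8 | (E)-8-ethylidene-6-methyl-1,4-dioxaspiro[4.4]nonan-7-one (racemic) | C/C=C1\CC2(OCCO2)C(C)C1=O | intermediate
9 | (E)-8-ethylidene-6-methyl-7-methylene-1,4-dioxaspiro[4.4]nonane (racemic) | C/C=C1\CC2(OCCO2)C(C)C1=C | intermediate
10 | methyl acetoacetate | COC(=O)CC(C)=O | starting material
11 | methyl 2-diazo-3-oxobutanoate | COC(=O)C(=[N+]=[N-])C(C)=O | intermediate
12 | methyl 3-(tert-butyldimethylsilyloxy)-2-diazobut-3-enoate | C=C(O[Si](C)(C)C(C)(C)C)C(=[N+]=[N-])C(=O)OC | intermediate
13 | cis-divinylcyclopropane from C5, C6 and C7, spiro at C5 of the ketal ring; C7 bears CO2Me and the 1-(TBSO)vinyl group cis to C1 (5S,7S; C4 epimers) | COC(=O)[C@@]1(C(=C)O[Si](C)(C)C(C)(C)C)C[C@@]12C(C)C3(OCCO3)C/C2=C\C | intermediate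
14 | (10S)-cycloadduct: C7 methyl ester, C8 TBS enol ether (C7=C8), C1=C5 alkene, C3 dioxolane, 4,10-dimethyl (C4 epimers) | COC(=O)C1=C(O[Si](C)(C)C(C)(C)C)C[C@H](C)C2=C(C1)C(C)C3(OCCO3)C2 | intermediate
15 | (10S)-β-keto ester: C8 ketone, C7 methyl ester, C1=C5 alkene, C3 dioxolane (C4 and C7 epimers) | COC(=O)C1CC2=C(CC3(OCCO3)C2C)[C@@H](C)CC1=O | intermediate
16 | (7S,8R,10S)-cis-hydroxy ester (C4 epimers) | COC(=O)[C@H]1CC2=C(CC3(OCCO3)C2C)[C@@H](C)C[C@H]1O | intermediate
17 | (7S,8R,10S)-methyl ketone: C7 acetyl, C8 hydroxyl (C4 epimers) | CC(=O)[C@H]1CC2=C(CC3(OCCO3)C2C)[C@@H](C)C[C@H]1O | intermediate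
18 | (7S,8R,10S)-diol: C7 2-hydroxypropan-2-yl, C8 hydroxyl, C1=C5 alkene, C3 dioxolane (C4 epimers) | CC(C)(O)[C@H]1CC2=C(CC3(OCCO3)C2C)[C@@H](C)C[C@H]1O | intermediate
19 | (7S,8R,10S)-8,11-dihydroxyguai-1(5)-en-3-one (β,γ-unsaturated ketone; C4 epimers) | CC(C)(O)[C@H]1CC2=C(CC(=O)C2C)[C@@H](C)C[C@H]1O | intermediate
20 | (1S,7S,8R,10S)-8,11-dihydroxyguai-4-en-3-one (1-epimer) | O[C@@H]1C[C@H](C)[C@@H]2CC(=O)C(C)=C2C[C@@H]1C(C)(C)O | intermediate
21 | (1R,7S,8R,10S)-8,11-dihydroxyguai-4-en-3-one | O[C@@H]1C[C@H](C)[C@H]2CC(=O)C(C)=C2C[C@@H]1C(C)(C)O | intermediate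
22 | (1R,7S,8R,10S)-11-hydroxy-8-propanoyloxyguai-4-en-3-one | CCC(=O)O[C@@H]1C[C@H](C)[C@H]2CC(=O)C(C)=C2C[C@@H]1C(C)(C)O | intermediate
23 | (1R,7S,8R,10S)-11-acetoxy-8-propanoyloxyguai-4-en-3-one | CCC(=O)O[C@@H]1C[C@H](C)[C@H]2CC(=O)C(C)=C2C[C@@H]1C(C)(C)OC(C)=O | target

**Step count and risks**

Total steps: 13. Longest linear sequence: 11 steps (1–4, then 7–13); the diazo ester branch is 2 steps.

Steps most likely to fail:

Step 7. The two enantiomers of the C4-racemic diene may respond differently to the chiral carbenoid, so that the slower one is cyclopropanated with poor facial selectivity and the enantiomeric purity at C10 is eroded. Part of the carbenoid may also add with the siloxyvinyl group trans to the C1 arm, giving a cyclopropane that does not rearrange. The fallback sets out from enone 6 and makes the diene as one enantiomer. Condensation of 6 with SAMP gives the hydrazone F1. Deprotonation with LiN(iPr)2 and methylation with MeI give the 6S methylated hydrazone F2, the auxiliary directing the azaenolate alkylation. Cleavage with aqueous CuCl2 gives the 6S ketone F3. Methylenation with Zn, CH2Br2 and TiCl4, which is not basic and should not epimerise the α-centre, gives the 6S diene F4, whose C4 methyl should lie anti to the face the catalyst selects. The cycloaddition of F4 with 12 then comes back to the route at 14, as a single C4 epimer.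

Step 9. The hindered bicyclic keto ester may be accepted poorly by the enzyme, or hydride may be delivered to the wrong face of C8 relative to C10. The fallback replaces enzyme control by metal-hydride control: asymmetric transfer hydrogenation with dynamic kinetic resolution, RuCl(p-cymene)[(S,S)-TsDPEN] or its (R,R) enantiomer (whichever delivers 8R), HCO2H/Et3N. It sets out from 15 and comes back at 16 without a new compound.

Step 11. Equilibration at C1 may stop at, or favour, the 1-epimer 20 (H1 anti to the C10 methyl), and prolonged base may move the alkene to C1=C2 and so epimerise C10. The fallback sets C1 before the ketone is unmasked and sets out from diol 18. Hydrogenation with [Ir(cod)(PCy3)(py)]PF6 and H2 in CH2Cl2, directed by the C8 and C11 hydroxyls, should add hydrogen to C1=C5 from their face and give the cis-fused saturated ketal diol F5. TsOH·H2O in THF/H2O gives the saturated ketone diol F6. TMSCl, NaI and Et3N in MeCN give the tris-silylated, more substituted C3=C4 silyl enol ether F7. Saegusa–Ito oxidation with Pd(OAc)2 in MeCN gives the bis-trimethylsilyl ether of the enone F8, and dilute HCl on work-up comes back to the route at 21 with C1 untouched.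

Further compounds
F1 | step 7 | SAMP hydrazone of 6 | COC[C@@H]1CCCN1N=C1CC2(OCCO2)C/C1=C\C
F2 | step 7 | (6S)-6-methyl SAMP hydrazone | COC[C@@H]1CCCN1N=C1[C@H](C)C2(OCCO2)C/C1=C\C
F3 | step 7 | (6S,E)-8-ethylidene-6-methyl-1,4-dioxaspiro[4.4]nonan-7-one | C/C=C1\CC2(OCCO2)[C@@H](C)C1=O
F4 | step 7 | (6S,E)-8-ethylidene-6-methyl-7-methylene-1,4-dioxaspiro[4.4]nonane | C/C=C1\CC2(OCCO2)[C@@H](C)C1=C
F0 | step 9 | none | none
F5 | step 11 | (1R,5S,7S,8R,10S)-ketal diol with saturated cis ring fusion: H1 and H5 on the face of the C8 and C11 oxygens (C4 epimers) | O[C@@H]1C[C@H](C)[C@H]2CC3(OCCO3)C(C)[C@H]2C[C@@H]1C(C)(C)O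
F6 | step 11 | (1R,5S,7S,8R,10S)-8,11-dihydroxyguaian-3-one (C4 epimers) | O[C@@H]1C[C@H](C)[C@H]2CC(=O)C(C)[C@H]2C[C@@H]1C(C)(C)O
F7 | step 11 | tris(trimethylsilyl) derivative: C3=C4 silyl enol ether and C8, C11 silyl ethers | C[Si](C)(C)O[C@@H]1C[C@H](C)[C@H]2CC(O[Si](C)(C)C)=C(C)[C@H]2C[C@@H]1C(C)(C)O[Si](C)(C)C
F8 | step 11 | 8,11-bis(trimethylsilyl) ether of 21 | C[Si](C)(C)O[C@@H]1C[C@H](C)[C@H]2CC(=O)C(C)=C2C[C@@H]1C(C)(C)O[Si](C)(C)C
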